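**Retrosynthetic overview**
1. 19 ⇒ 18: C3–O bond by intramolecular oxa-Michael addition of a tertiary hydroperoxide to the butenolide; the 1,2-dioxane ring is formed last and the cis ring fusion sets C3.
2. 18 ⇒ 17: C6–O bond by catalyst-controlled Markovnikov addition of H2O2 to the 1,1-disubstituted alkene (sets C6).
3. 17 ⇒ 15 ⇒ 14: γ-lactone ring (formed first) from an α-hydroxy aldehyde and Ph3P=C=C=O; C4–C5 bond and the C4 stereocentre from a [Cu((S,S)-tBu-box)](SbF6)2-catalysed pyruvate–ene reaction of triene 12 with methyl pyruvate 13.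
4. 12 ⇒ 10 + 6: E-C11=C12 by Julia–Kocienski olefination; 10 from (R)-citronellic acid 7 (source of C8), 6 from styrene 1 and 5-bromopent-1-ene 2 by E-selective cross-metathesis.

Assumption: atom labels C1–C16 follow plakortolide numbering (C1 lactone carbonyl, C3 the CH–OO carbon, C4 and C6 the quaternary carbons, C8 the methyl-bearing CH); the (S,S) catalyst named in step 8 is taken as the antipode that gives 4S, and the mirror-image catalyst is used if a test run shows the opposite sense. In step 11, whichever antipode of the catalyst gives 6R in a test run is meant.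

**Route**

Step 1
Reactants: 1 styrene; 2 5-bromopent-1-ene
Product: 3 (E)-(5-bromopent-1-en-1-yl)benzene
Conditions: second-generation Grubbs catalyst (H2IMes)(PCy3)Cl2Ru=CHPh (2 mol %), styrene (3 equiv), CH2Cl2, 40 °C
Reagents that add atoms: none
Why: Olefin cross-metathesis of a terminal alkene with excess styrene gives the thermodynamically favoured E-β-alkylstyrene (E:Z typically > 20:1) with loss of ethene, the primary bromide being inert.

Step 2
Reactants: 3 (E)-(5-bromopent-1-en-1-yl)benzene; 4 1-phenyl-1H-tetrazole-5-thiol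
Product: 5 1-phenyl-5-{[(4E)-5-phenylpent-4-en-1-yl]sulfanyl}-1H-tetrazole
Conditions: K2CO3, DMF, rt
Reagents that add atoms: none
Why: SN2 S-alkylation of the soft thiolate by the primary bromide (thioether synthesis) is high-yielding and does not touch the styrene.

Step 3
Reactants: 5 1-phenyl-5-{[(4E)-5-phenylpent-4-en-1-yl]sulfanyl}-1H-tetrazole
Product: 6 1-phenyl-5-{[(4E)-5-phenylpent-4-en-1-yl]sulfonyl}-1H-tetrazole
Conditions: (NH4)6Mo7O24·4H2O (10 mol %), 30% aq. H2O2, EtOH, 0 °C to rt
Reagents that add atoms: hydrogen peroxide, OO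
Why: Molybdate-catalysed peroxide oxidation of sulfide to sulfone is chemoselective for sulfur over the conjugated alkene and gives the Julia–Kocienski sulfone.

Step 4
Reactants: 7 (3R)-3,7-dimethyloct-6-enoic acid ((R)-citronellic acid)
Product: 8 (4R)-4,8-dimethylnon-7-en-2-one
Conditions: MeLi (2.2 equiv), Et2O, 0 °C to rt; inverse quench into cold 1 M HCl
Reagents that add atoms: methyllithium, [Li]C
Why: Addition of two equivalents of methyllithium to a carboxylic acid stops at the dilithium gem-diolate, which gives the methyl ketone on work-up (acid-to-ketone organolithium reaction), and the stereocentre of 7 is untouched and becomes C8.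

Step 5
Reactants: 8 (4R)-4,8-dimethylnon-7-en-2-one
Product: 10 (4R)-4-methyl-6-oxoheptanal, via ozonide 9 (not isolated)
Conditions: O3, CH2Cl2, −78 °C; then Me2S, −78 °C to rt
Reagents that add atoms: ozone, [O-][O+]=O
Why: Ozonolysis with reductive work-up (Criegee mechanism) cleaves the only alkene while the ketone is inert, releasing the aldehyde for olefination.

Step 6
Reactants: 10 (4R)-4-methyl-6-oxoheptanal; 6 1-phenyl-5-{[(4E)-5-phenylpent-4-en-1-yl]sulfonyl}-1H-tetrazole
Product: 11 (4R,7E,11E)-4-methyl-12-phenyldodeca-7,11-dien-2-one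
Conditions: 6 (1.2 equiv), KN(SiMe3)2 (1.15 equiv), DME, −60 °C, 30 min; then 10, −60 °C to rt
Reagents that add atoms: none
Why: Julia–Kocienski olefination of an unbranched aldehyde with a potassium-metalated 1-phenyltetrazolyl sulfone in DME gives the E-1,2-disubstituted alkene (typically ≥ 95:5) through addition, Smiles rearrangement and anti-elimination, and the pre-formed sulfonyl anion adds to the aldehyde much faster than to the methyl ketone.

Step 7
Reactants: 11 (4R,7E,11E)-4-methyl-12-phenyldodeca-7,11-dien-2-one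
Product: 12 (4R,7E,11E)-2,4-dimethyl-12-phenyldodeca-1,7,11-triene
Conditions: Ph3PCH3Br (1.5 equiv), KOtBu (1.4 equiv), THF, 0 °C to rt
Reagents that add atoms: methyltriphenylphosphonium bromide, C[P+](c1ccccc1)(c1ccccc1)c1ccccc1.[Br-]
Why: Wittig methylenation converts the methyl ketone into the 1,1-disubstituted alkene (the ene donor) without affecting the non-epimerisable β-stereocentre.

Step 8
Reactants: 12 (4R,7E,11E)-2,4-dimethyl-12-phenyldodeca-1,7,11-triene; 13 methyl pyruvate
Product: 14 methyl (2S,6R,9E,13E)-2-hydroxy-2,6-dimethyl-4-methylidene-14-phenyltetradeca-9,13-dienoate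
Conditions: [Cu((S,S)-tBu-box)](SbF6)2 (10 mol %), methyl pyruvate (3 equiv), CH2Cl2, 40 °C
Reagents that add atoms: none
Why: Evans-type catalytic enantioselective carbonyl-ene reaction in which pyruvate chelated to the square-planar divalent copper centre of [Cu((S,S)-tBu-box)](SbF6)2 exposes one ketone face and only the nucleophilic 1,1-disubstituted alkene reacts, forming C4–C5 and setting C4 as S under catalyst control; any minor ene regioisomer (hydrogen taken from C7) is carried along because it gives the same tertiary cation in step 11.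

Step 9
Reactants: 14 methyl (2S,6R,9E,13E)-2-hydroxy-2,6-dimethyl-4-methylidene-14-phenyltetradeca-9,13-dienoate
Product: 15 (2S,6R,9E,13E)-2-hydroxy-2,6-dimethyl-4-methylidene-14-phenyltetradeca-9,13-dienal
Conditions: iBu2AlH (2.3 equiv), CH2Cl2, −78 °C; aqueous potassium sodium tartrate; used crude
Reagents that add atoms: none
Why: Partial ester reduction with iBu2AlH at −78 °C stops at the aluminium hemiacetal, which is stabilised by chelation to the neighbouring alkoxide, and gives the non-enolisable α-hydroxy aldehyde on work-up.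

Step 10
Reactants: 15 (2S,6R,9E,13E)-2-hydroxy-2,6-dimethyl-4-methylidene-14-phenyltetradeca-9,13-dienal
Product: 17 (5S)-5-methyl-5-[(4R,7E,11E)-4-methyl-2-methylidene-12-phenyldodeca-7,11-dien-1-yl]furan-2(5H)-one, via ester ylide 16 (not isolated)
Conditions: Ph3P=C=C=O (1.3 equiv), toluene, 90 °C
Reagents that add atoms: (triphenylphosphoranylidene)ketene, O=C=C=P(c1ccccc1)(c1ccccc1)c1ccccc1
Why: Bestmann butenolide synthesis in which the tertiary hydroxyl adds across the cumulated ylide and the resulting ester ylide closes by intramolecular Wittig olefination onto the adjacent aldehyde, forming the γ-lactone ring with the Z-alkene enforced by the ring and C4 unchanged.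

Step 11
Reactants: 17 (5S)-5-methyl-5-[(4R,7E,11E)-4-methyl-2-methylidene-12-phenyldodeca-7,11-dien-1-yl]furan-2(5H)-one
Product: 18 (5S)-5-[(2R,4R,7E,11E)-2-hydroperoxy-2,4-dimethyl-12-phenyldodeca-7,11-dien-1-yl]-5-methylfuran-2(5H)-one
Conditions: chiral IDPi Brønsted acid [imidodiphosphorimidate from two like-handed 3,3′-bis(4-tert-butylphenyl)-BINOL phosphoryl units, each P bearing =N–SO2CF3] (5 mol %, enantiomer chosen for the C6 configuration of 18), anhydrous H2O2 (2 M in Et2O, 5 equiv), CHCl3, −20 to 0 °C; cold aq. NaHCO3 wash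
Reagents that add atoms: hydrogen peroxide, OO
Why: Proposed new method: catalyst-controlled Markovnikov hydroperoxidation of an unactivated alkene, in which the strong confined chiral acid protonates only the 1,1-disubstituted alkene (tertiary cation; the E-dialkyl alkene and the β-alkylstyrene would give secondary cations and are expected to react orders of magnitude more slowly) and H2O2 hydrogen-bonded to the imidodiphosphorimidate anion is delivered within the chiral contact ion pair to one face of the C6 cation, whose two CH2 arms (neopentyl-type butenolide arm versus β-branched alkyl arm) are differentiated by the pocket, so that the C6–O bond and the 6R centre are set under catalyst control in the matched pairing with the 4S,8R substrate; the closest known reaction types are the imidodiphosphorimidate-catalysed asymmetric intramolecular hydroalkoxylation and hydrolactonisation of unactivated 1,1-disubstituted alkenes and the sulfuric-acid-catalysed addition of H2O2 to 2-methylalk-1-enes.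

Step 12
Reactants: 18 (5S)-5-[(2R,4R,7E,11E)-2-hydroperoxy-2,4-dimethyl-12-phenyldodeca-7,11-dien-1-yl]-5-methylfuran-2(5H)-one
Product: 19 (1S,4R,6S)-4,6-dimethyl-4-[(2R,5E,9E)-2-methyl-10-phenyldeca-5,9-dien-1-yl]-2,3,7-trioxabicyclo[4.3.0]nonan-8-one (target; 3S,4S,6R,8R in plakortolide numbering)
Conditions: Et2NH (0.5 equiv), CF3CH2OH, rt
Reagents that add atoms: none
Why: Base-catalysed intramolecular oxa-Michael addition (6-exo) of the hydroperoxide to the butenolide forms the C3–O bond and the 1,2-dioxane ring, and because the five-membered lactone can only be cis-fused the C4 centre sets C3 as S while C6 and C8 are untouched.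

**Compound list**
1 | styrene | C=Cc1ccccc1 | starting material
2 | 5-bromopent-1-ene | C=CCCCBr | starting material
3 | (E)-(5-bromopent-1-en-1-yl)benzene | BrCCC/C=C/c1ccccc1 | intermediate
4 | 1-phenyl-1H-tetrazole-5-thiol | Sc1nnnn1-c1ccccc1 | starting material
5 | 1-phenyl-5-{[(4E)-5-phenylpent-4-en-1-yl]sulfanyl}-1H-tetrazole | S(CCC/C=C/c1ccccc1)c1nnnn1-c1ccccc1 | intermediate
6 | 1-phenyl-5-{[(4E)-5-phenylpent-4-en-1-yl]sulfonyl}-1H-tetrazole | O=S(=O)(CCC/C=C/c1ccccc1)c1nnnn1-c1ccccc1 | intermediate
7 | (3R)-3,7-dimethyloct-6-enoic acid | C[C@H](CCC=C(C)C)CC(=O)O | starting material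
8 | (4R)-4,8-dimethylnon-7-en-2-one | C[C@H](CCC=C(C)C)CC(C)=O | intermediate
9 | 5,5-dimethyl-3-[(3R)-3-methyl-5-oxohexyl]-1,2,4-trioxolane (ozonide, both epimers at the ring CH) | C[C@H](CCC1OOC(C)(C)O1)CC(C)=O | intermediate
10 | (4R)-4-methyl-6-oxoheptanal | C[C@H](CCC=O)CC(C)=O | intermediate
11 | (4R,7E,11E)-4-methyl-12-phenyldodeca-7,11-dien-2-one | C[C@H](CC/C=C/CC/C=C/c1ccccc1)CC(C)=O | intermediate
12 | (4R,7E,11E)-2,4-dimethyl-12-phenyldodeca-1,7,11-triene | C[C@H](CC/C=C/CC/C=C/c1ccccc1)CC(C)=C | intermediate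
13 | methyl pyruvate | COC(=O)C(C)=O | starting material
14 | methyl (2S,6R,9E,13E)-2-hydroxy-2,6-dimethyl-4-methylidene-14-phenyltetradeca-9,13-dienoate | COC(=O)[C@@](C)(O)CC(=C)C[C@H](C)CC/C=C/CC/C=C/c1ccccc1 | intermediate
15 | (2S,6R,9E,13E)-2-hydroxy-2,6-dimethyl-4-methylidene-14-phenyltetradeca-9,13-dienal | O=C[C@@](C)(O)CC(=C)C[C@H](C)CC/C=C/CC/C=C/c1ccccc1 | intermediate
16 | (2S,6R,9E,13E)-2,6-dimethyl-4-methylidene-1-oxo-14-phenyltetradeca-9,13-dien-2-yl (triphenylphosphoranylidene)acetate (ester ylide) | O=C[C@@](C)(OC(=O)C=P(c1ccccc1)(c1ccccc1)c1ccccc1)CC(=C)C[C@H](C)CC/C=C/CC/C=C/c1ccccc1 | intermediate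
17 | (5S)-5-methyl-5-[(4R,7E,11E)-4-methyl-2-methylidene-12-phenyldodeca-7,11-dien-1-yl]furan-2(5H)-one | C[C@H](CC/C=C/CC/C=C/c1ccccc1)CC(=C)C[C@]1(C)OC(=O)C=C1 | intermediate
18 | (5S)-5-[(2R,4R,7E,11E)-2-hydroperoxy-2,4-dimethyl-12-phenyldodeca-7,11-dien-1-yl]-5-methylfuran-2(5H)-one | C[C@H](CC/C=C/CC/C=C/c1ccccc1)C[C@@](C)(OO)C[C@]1(C)OC(=O)C=C1 | intermediate
19 | (1S,4R,6S)-4,6-dimethyl-4-[(2R,5E,9E)-2-methyl-10-phenyldeca-5,9-dien-1-yl]-2,3,7-trioxabicyclo[4.3.0]nonan-8-one | C[C@H](CC/C=C/CC/C=C/c1ccccc1)C[C@]1(C)C[C@]2(C)OC(=O)C[C@@H]2OO1 | target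

**Step count**
Total: 12 steps. Longest linear sequence: 10 steps (from 1 or 2 to 19, steps 1–3 and then 6–12); the branch from 7 (steps 4–12) is 9 steps.

**Steps most likely to fail, with fallbacks**

Step 11 (the new hydroperoxidation). Risks are insufficient facial control at C6, loss of selectivity by re-ionisation of 18 under the acid, and capture of the C6 cation by the C11=C12 alkene. The fallback gives up reagent control and uses known chemistry. It sets out from 17 and comes back at 19. Classical sulfuric-acid-catalysed Markovnikov perhydrolysis of the 2-substituted alk-1-ene (anhydrous ethereal H2O2, catalytic H2SO4, 0 °C) gives 18 together with its C6 epimer, (5S)-5-[(2S,4R,7E,11E)-2-hydroperoxy-2,4-dimethyl-12-phenyldodeca-7,11-dien-1-yl]-5-methylfuran-2(5H)-one F1. The mixture is cyclised under the step 12 conditions to 19 and its 6-epimer, (1S,4S,6S)-4,6-dimethyl-4-[(2R,5E,9E)-2-methyl-10-phenyldeca-5,9-dien-1-yl]-2,3,7-trioxabicyclo[4.3.0]nonan-8-one F2, and the two diastereomers are separated by chromatography.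

Step 8 (pyruvate–ene). Risks are low conversion with the less reactive ketone enophile and a mixture of ene regioisomers (hydrogen from the methyl group versus from C7). The fallback replaces the ene reaction by a Mukaiyama aldol and a methylenation. It sets out from 11 and comes back at 14. Kinetic enolisation on the methyl side (LiN(iPr)2, Me3SiCl, THF, −78 °C) gives the silyl enol ether (4R,7E,11E)-4-methyl-12-phenyl-2-(trimethylsilyloxy)dodeca-1,7,11-triene F3. Mukaiyama aldol addition to methyl pyruvate catalysed by [Cu((S,S)-tBu-box)](OTf)2 (THF, −78 °C, then dilute HCl) gives methyl (2S,6R,9E,13E)-2-hydroxy-2,6-dimethyl-4-oxo-14-phenyltetradeca-9,13-dienoate F4 as a single constitutional isomer. Ketone-selective methylenation (Zn, CH2Br2, TiCl4, THF) then gives 14.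

Step 6 (Julia–Kocienski on the keto-aldehyde). Risks are base-induced intramolecular aldol reaction of 10 and competing attack at the ketone. The fallback removes the ketone before the olefination. It sets out from 8 and comes back at 12. Wittig methylenation of 8 gives (4R)-2,4,8-trimethylnona-1,7-diene F5. The more electron-rich trisubstituted alkene is epoxidised selectively (mCPBA, 1.0 equiv, CH2Cl2, −20 °C) to 3-[(3R)-3,5-dimethylhex-5-en-1-yl]-2,2-dimethyloxirane F6. Cleavage with H5IO6 (THF/H2O) gives (4R)-4,6-dimethylhept-6-enal F7, which undergoes the same Julia–Kocienski olefination with 6 to give 12.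

**Further compounds**
F1 | step 11 | (5S)-5-[(2S,4R,7E,11E)-2-hydroperoxy-2,4-dimethyl-12-phenyldodeca-7,11-dien-1-yl]-5-methylfuran-2(5H)-one | C[C@H](CC/C=C/CC/C=C/c1ccccc1)C[C@](C)(OO)C[C@]1(C)OC(=O)C=C1
F2 | step 11 | (1S,4S,6S)-4,6-dimethyl-4-[(2R,5E,9E)-2-methyl-10-phenyldeca-5,9-dien-1-yl]-2,3,7-trioxabicyclo[4.3.0]nonan-8-one | C[C@H](CC/C=C/CC/C=C/c1ccccc1)C[C@@]1(C)C[C@]2(C)OC(=O)C[C@@H]2OO1
F3 | step 8 | (4R,7E,11E)-4-methyl-12-phenyl-2-(trimethylsilyloxy)dodeca-1,7,11-triene | C[C@H](CC/C=C/CC/C=C/c1ccccc1)CC(=C)O[Si](C)(C)C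
F4 | step 8 | methyl (2S,6R,9E,13E)-2-hydroxy-2,6-dimethyl-4-oxo-14-phenyltetradeca-9,13-dienoate | COC(=O)[C@@](C)(O)CC(=O)C[C@H](C)CC/C=C/CC/C=C/c1ccccc1
F5 | step 6 | (4R)-2,4,8-trimethylnona-1,7-diene | C[C@H](CCC=C(C)C)CC(C)=C
F6 | step 6 | 3-[(3R)-3,5-dimethylhex-5-en-1-yl]-2,2-dimethyloxirane | C[C@H](CCC1OC1(C)C)CC(C)=C
F7 | step 6 | (4R)-4,6-dimethylhept-6-enal | C[C@H](CCC=O)CC(C)=C
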